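The data come from a simulation for an exercise; the scatter is artificial.

**One step fails.** Picture a one-step world: electrophile plus nucleophile gives target, and what the electrophile loses the target gains. The east run disagrees: by 0.667 min the electrophile has lost 18.7%, yet the target holds 5.2%. So you add the second path, self-condensation, second order in electrophile.

| setting | east | south-east | flask |
|---|---|---|---|
| electrophile | 0.025 M | 0.10 M | 0.050 M |
| nucleophile | 0.125 M | 0.125 M | 0.125 M |
| remark | run made earlier | run made earlier |  |
| time |  |  | 15 min |

| run | time / min | electrophile / % | target / % |
|---|---|---|---|
| east | 0.667 | 81.3 | 5.2 |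
| east | 1.50 | 64.9 | 10.3 |
| east | 4.00 | 38.5 | 21.5 |
| east | 10.0 | 16.7 | 32.5 |
| south-east | 1.00 | 46.4 | 5.8 |
| south-east | 3.00 | 20.7 | 10.5 |
| south-east | 6.00 | 10.7 | 13.3 |
| south-east | 10.0 | 5.8 | 14.6 |

(each reading ± 0.5 percentage points)

- percent here means electrophile units held: one self-condensation product counts as two
- the analysis behind the earlier runs scatters by 0.5 percentage points, standard deviation
- what may be going on: nucleophile + acid set free <-> protonated nucleophile; electrophile + nucleophile -> acid set free + target; target <-> isomer of the product; 2 electrophile -> self-condensation product
- the earlier runs do not show how much of nucleophile is bound; that part of a forecast is a guess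

* part of the electrophile that has reacted at 15 min
* share of the unused nucleophile that is free and not bound as protonated nucleophile, at 15 min

**Frozen constants.** Let k, the pseudo-first-order constant, be the target's rate of formation over c(electrophile). The first east reading gives 0.0860 min⁻¹, the last two give 0.0702 min⁻¹. Freeze k at their mean, 0.0781 min⁻¹. Let s be the remaining electrophile loss over c(electrophile) squared. The first readings give 0.166 M⁻¹ s⁻¹ in the east run and 0.172 M⁻¹ s⁻¹ in the south-east run.

**The crossover.** Their ratio k/s, 0.00785 M, is the crossover concentration, the c(electrophile) at which both paths use electrophile equally fast. The flask starts at 6.37 times that.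

**The flask.** With both frozen, the reciprocal of c(electrophile) plus the reciprocal of the crossover grows by exp(kt). At 15 min you reckon 0.00287 M left in the flask, so 94.3% reacted. In the same reckoning, target formed in the flask is the crossover times the logarithm of (crossover + charge)/(crossover + rest): 0.0132 M.

**Weak link.** The runs do not show the binding. If each acid set free binds a nucleophile, the free share is 88.2%; without binding, 100%. Now reforge this from the sag. In the east run, k fell to 0.816 of its first reading. At the mean target of the last two readings, full binding predicts 0.892, no binding 0.946. The reading, scattered as it is, stands lower than the full-binding figure, so you commit to 88.2%.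

**The result.** The forecast gives 94.2% (93.3% to 95%) and 91% (88.5% to 97%), above your free share, and says of the binding “this remains a guess”. The flask gives 94.1% reacted and 87.9% of its unused nucleophile free.

    nucleophile + acid set free ⇌ protonated nucleophile, settled at all times (K = 2980 M⁻¹)
    electrophile + nucleophile → acid set free + target (k = 0.0121 M⁻¹ s⁻¹)
    target ⇌ isomer of the product (K = 0.498, k = 4.58 × 10⁻⁵ s⁻¹)
    2 electrophile → self-condensation product (k = 0.0840 M⁻¹ s⁻¹)

**Richer nucleophile.** Take k in the neighbour charged with 0.50 M of nucleophile as following that charge, scaled by 4.00, and you reckon its crossover at 0.0314 M. With 0.31% of its electrophile left, its rest stands far below that crossover, and the same logarithm gives 59.8% of its charged electrophile as target formed. That neighbour holds 59.4% target and 2.04% isomer of the product at 15.0 min.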